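## Retrosynthetic overview

1. Target 22 ⇒ dienal 19 + but-3-en-2-one: a syn-selective boron reductive aldol makes the last C–C bond and the two side-chain stereocentres.
2. 19 ⇒ lactone 13 + iododienol 16: Pd-catalysed alkenylation of the lactone zinc enolate anti to the C4 methyl, then allylic oxidation.
3. 13 ⇒ ethynyl lactone 8 + vinyl iodide 11: methylalumination / Negishi diene coupling; 11 comes from hexanal in two steps.
4. 8 ⇒ trans-β-lactone 4 by a one-carbon ring expansion (carbenoid 1,2-shift through an ynolate); 4 ⇒ propanoyl bromide + silyl ynal.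
5. Ring order: the oxetan-2-one is formed first (step 1) and expanded to the oxolan-2-one (step 2); there is no other ring.

Assumption: catalyst antipodes are named from the usual facial models ((R)-prolinol ether gives (S)-10; (+)-Ipc2BH gives Re-face aldol addition; the step 1 catalyst antipode is the one giving (3R,4S)); if a model proved reversed, the mirror-image catalyst would be used with no other change.

## Route

Step 1
Reactants: 1 propanoyl bromide; 2 3-(trimethylsilyl)prop-2-ynal
Product: 4 (3R,4S)-3-methyl-4-[(trimethylsilyl)ethynyl]oxetan-2-one, via methylketene 3 (not isolated)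
Conditions: (salen)Al–bis(pyridinium bromide) catalyst (10 mol%), iPr2NEt, CH2Cl2, −70 °C
Reagents that add atoms: none
Why: Catalytic asymmetric ketene–aldehyde cyclocondensation (aldol–lactonisation); the Lewis acid/ammonium ion-pair catalyst enforces an open aldol transition state that gives the trans-lactone, and the catalyst antipode sets both centres as (3R,4S).

Step 2
Reactants: 4 (3R,4S)-3-methyl-4-[(trimethylsilyl)ethynyl]oxetan-2-one
Product: 8 (4S,5S)-5-ethynyl-4-methyloxolan-2-one, via lithium dibromoketone alkoxide 5 (not isolated), via dilithium ynolate 6 (not isolated), via TMS-lactone 7 (not isolated)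
Conditions: CH2Br2 (1.1 equiv), LiTMP (2.2 equiv), THF, −90 °C, then 4; n-BuLi, −78 → 0 °C; MeOH, −78 °C → rt; 1 M HCl
Reagents that add atoms: dibromomethane, BrCBr
Why: Proposed new method: LiCHBr2 adds to the strained lactone C=O and acyl–O cleavage gives the dibromomethyl ketone alkoxide 5; deprotonation and Br/Li exchange give a bromo-lithio enolate carbenoid in which C3 undergoes a 1,2-shift (with retention) to the carbenoid carbon, forming ynolate 6; C-protonation gives a ketene that the C4 alkoxide captures 5-exo, so the four-membered ring becomes the five-membered lactone with both stereocentres untouched, and LiOMe formed in the quench removes the alkynyl silyl group; the closest known reaction is the Kowalski ester homologation of acyclic esters via ynolates, which has not been shown as a β-lactone to γ-lactone ring expansion.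

Step 3
Reactants: 9 hexanal
Product: 10 (2S)-2-(hydroxymethyl)hexanal
Conditions: (R)-α,α-diphenylprolinol TMS ether (10 mol%), 37% aq. HCHO, pH 7 phosphate buffer, toluene, rt; used crude
Reagents that add atoms: formaldehyde, C=O
Why: Enamine-catalysed α-hydroxymethylation; the diaryl(silyloxy)methyl group shields one face of the (E)-enamine, so formaldehyde adds to the other and sets C2 as (S).

Step 4
Reactants: 10 (2S)-2-(hydroxymethyl)hexanal
Product: 11 (2R,3E)-2-butyl-4-iodobut-3-en-1-ol
Conditions: CrCl2 (6 equiv), CHI3 (2 equiv), 1,4-dioxane/THF 6:1, 0 °C → rt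
Reagents that add atoms: iodoform, IC(I)I
Why: Takai iodo-olefination gives the (E)-vinyl iodide under non-basic conditions, so the α-stereocentre is untouched (its label changes to R only through CIP priorities).

Step 5
Reactants: 8 (4S,5S)-5-ethynyl-4-methyloxolan-2-one; 11 (2R,3E)-2-butyl-4-iodobut-3-en-1-ol
Product: 13 (4S,5S)-5-[(2E,4E,6R)-6-(hydroxymethyl)deca-2,4-dien-2-yl]-4-methyloxolan-2-one, via alkenylalane 12 (not isolated)
Conditions: Me3Al (3 equiv), Cp2ZrCl2 (20 mol%), H2O (1 equiv), CH2Cl2, −23 °C; then 11, ZnCl2 (cat.), Pd(PPh3)4 (5 mol%), THF, 0 °C → rt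
Reagents that add atoms: trimethylaluminium, C[Al](C)C
Why: Negishi Zr-catalysed methylalumination (syn, methyl to the internal carbon) gives the (E)-alkenylalane, which couples with 11 under Pd/Zn (Negishi coupling) with retention on both partners; no stereocentre is formed or touched.

Step 6
Reactants: 14 (E)-pent-2-en-4-yn-1-ol
Product: 16 (2E,4E)-5-iodo-4-methylpenta-2,4-dien-1-ol, via dienylalane 15 (not isolated)
Conditions: Me3Al (3 equiv), Cp2ZrCl2 (25 mol%), CH2Cl2, 0 °C → rt; then I2, THF, −30 °C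
Reagents that add atoms: trimethylaluminium, C[Al](C)C; iodine, II
Why: Negishi carboalumination then iodinolysis; syn methylalumination of the terminal alkyne and Al-to-I exchange with retention fix the (4E) geometry.

Step 7
Reactants: 13 (4S,5S)-5-[(2E,4E,6R)-6-(hydroxymethyl)deca-2,4-dien-2-yl]-4-methyloxolan-2-one; 16 (2E,4E)-5-iodo-4-methylpenta-2,4-dien-1-ol
Product: 18 (3S,4S,5S)-3-[(1E,3E)-5-hydroxy-2-methylpenta-1,3-dien-1-yl]-5-[(2E,4E,6R)-6-(hydroxymethyl)deca-2,4-dien-2-yl]-4-methyloxolan-2-one, via zinc enolate 17 (not isolated)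
Conditions: LiHMDS (2.2 equiv), THF, −78 °C; ZnCl2 (2.4 equiv), → 0 °C; then 16 (1.2 equiv, as its lithium alkoxide from 1.2 equiv LiHMDS), Pd(dba)2 (5 mol%), Q-Phos (5 mol%), rt
Reagents that add atoms: none
Why: Pd-catalysed α-alkenylation of a zinc lactone enolate (Negishi-type enolate coupling); the alkenyl-Pd bonds to the enolate face anti to the C4 methyl, setting C3 as (S) (3,4-trans), and the weakly basic zinc enolate should not deprotonate the β,γ-unsaturated product.

Step 8
Reactants: 18 (3S,4S,5S)-3-[(1E,3E)-5-hydroxy-2-methylpenta-1,3-dien-1-yl]-5-[(2E,4E,6R)-6-(hydroxymethyl)deca-2,4-dien-2-yl]-4-methyloxolan-2-one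
Product: 19 (2E,4E)-5-{(3S,4S,5S)-5-[(2E,4E,6R)-6-(hydroxymethyl)deca-2,4-dien-2-yl]-4-methyl-2-oxooxolan-3-yl}-4-methylpenta-2,4-dienal
Conditions: MnO2 (20 equiv), CH2Cl2, rt; filtered and used at once
Reagents that add atoms: none
Why: Chemoselective allylic oxidation; MnO2 oxidises only the dienylic primary alcohol, leaves the saturated CH2OH, and is neutral so the labile C3–H is not epimerised.

Step 9
Reactants: 19 (2E,4E)-5-{(3S,4S,5S)-5-[(2E,4E,6R)-6-(hydroxymethyl)deca-2,4-dien-2-yl]-4-methyl-2-oxooxolan-3-yl}-4-methylpenta-2,4-dienal; 20 but-3-en-2-one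
Product: 22 (3S,4S,5S)-3-[(1E,3E,5S,6R)-5-hydroxy-2,6-dimethyl-7-oxoocta-1,3-dien-1-yl]-5-[(2E,4E,6R)-6-(hydroxymethyl)deca-2,4-dien-2-yl]-4-methyloxolan-2-one, via enol borinate 21 (not isolated)
Conditions: (+)-Ipc2BH (3.0 equiv), 20 (3.3 equiv), Et2O, 0 °C, 2 h; then 19, −78 → −20 °C; MeOH, pH 7 buffer, 30% H2O2, 0 °C
Reagents that add atoms: none
Why: Boron-mediated reductive aldol; 1,4-hydroboration of the s-cis enone gives the (Z)-enol borinate, which adds through a Zimmerman–Traxler chair (syn) with the Ipc ligands selecting the aldehyde Re face to set (5S,6R), while excess enol borinate masks the free CH2OH until work-up.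

## Compound list

1 | propanoyl bromide | CCC(=O)Br | starting material
2 | 3-(trimethylsilyl)prop-2-ynal | C[Si](C)(C)C#CC=O | starting material
3 | methylketene | CC=C=O | intermediate
4 | (3R,4S)-3-methyl-4-[(trimethylsilyl)ethynyl]oxetan-2-one | C[Si](C)(C)C#C[C@H]1OC(=O)[C@@H]1C | intermediate
5 | lithium alkoxide of (3R,4S)-1,1-dibromo-4-hydroxy-3-methyl-6-(trimethylsilyl)hex-5-yn-2-one | C[Si](C)(C)C#C[C@@H]([O-])[C@@H](C)C(=O)C(Br)Br.[Li+] | intermediate
6 | dilithium (3S,4S)-3-methyl-4-oxido-6-(trimethylsilyl)hexa-1,5-diyn-1-olate | C[Si](C)(C)C#C[C@@H]([O-])[C@@H](C)C#C[O-].[Li+].[Li+] | intermediate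
7 | (4S,5S)-4-methyl-5-[(trimethylsilyl)ethynyl]oxolan-2-one | C[Si](C)(C)C#C[C@H]1OC(=O)C[C@@H]1C | intermediate
8 | (4S,5S)-5-ethynyl-4-methyloxolan-2-one | C#C[C@H]1OC(=O)C[C@@H]1C | intermediate
9 | hexanal | CCCCCC=O | starting material
10 | (2S)-2-(hydroxymethyl)hexanal | CCCC[C@H](C=O)CO | intermediate
11 | (2R,3E)-2-butyl-4-iodobut-3-en-1-ol | CCCC[C@H](/C=C/I)CO | intermediate
12 | dimethyl{(1E)-2-[(2S,3S)-3-methyl-5-oxooxolan-2-yl]prop-1-en-1-yl}alane | C[Al](C)/C=C(\C)[C@H]1OC(=O)C[C@@H]1C | intermediate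
13 | (4S,5S)-5-[(2E,4E,6R)-6-(hydroxymethyl)deca-2,4-dien-2-yl]-4-methyloxolan-2-one | CCCC[C@H](/C=C/C=C(\C)[C@H]1OC(=O)C[C@@H]1C)CO | intermediate
14 | (E)-pent-2-en-4-yn-1-ol | C#C/C=C/CO | starting material
15 | {(1E,3E)-5-[(dimethylalumanyl)oxy]-2-methylpenta-1,3-dien-1-yl}dimethylalane | C[Al](C)/C=C(C)/C=C/CO[Al](C)C | intermediate
16 | (2E,4E)-5-iodo-4-methylpenta-2,4-dien-1-ol | I/C=C(C)/C=C/CO | intermediate
17 | bis(chlorozinc) enolate–alkoxide of 13 | CCCC[C@H](/C=C/C=C(\C)[C@H]1OC(O[Zn]Cl)=C[C@@H]1C)CO[Zn]Cl | intermediate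
18 | (3S,4S,5S)-3-[(1E,3E)-5-hydroxy-2-methylpenta-1,3-dien-1-yl]-5-[(2E,4E,6R)-6-(hydroxymethyl)deca-2,4-dien-2-yl]-4-methyloxolan-2-one | CCCC[C@H](/C=C/C=C(\C)[C@H]1OC(=O)[C@@H](/C=C(C)/C=C/CO)[C@@H]1C)CO | intermediate
19 | (2E,4E)-5-{(3S,4S,5S)-5-[(2E,4E,6R)-6-(hydroxymethyl)deca-2,4-dien-2-yl]-4-methyl-2-oxooxolan-3-yl}-4-methylpenta-2,4-dienal | CCCC[C@H](/C=C/C=C(\C)[C@H]1OC(=O)[C@@H](/C=C(C)/C=C/C=O)[C@@H]1C)CO | intermediate
20 | but-3-en-2-one | CC(=O)C=C | starting material
21 | (Z)-but-2-en-2-yl diisopinocampheylborinate (Ipc from (−)-α-pinene) | C/C=C(/C)OB([C@H]1C[C@H]2C[C@@H]([C@@H]1C)C2(C)C)[C@H]1C[C@H]2C[C@@H]([C@@H]1C)C2(C)C | intermediate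
22 | (3S,4S,5S)-3-[(1E,3E,5S,6R)-5-hydroxy-2,6-dimethyl-7-oxoocta-1,3-dien-1-yl]-5-[(2E,4E,6R)-6-(hydroxymethyl)deca-2,4-dien-2-yl]-4-methyloxolan-2-one | CCCC[C@H](/C=C/C=C(\C)[C@H]1OC(=O)[C@@H](/C=C(C)/C=C/[C@H](O)[C@@H](C)C(C)=O)[C@@H]1C)CO | target

## Step count and risks

Total steps: 9. Longest linear sequence: 6 (steps 1, 2, 5, 7, 8, 9; the hexanal branch 3, 4, 5, 7, 8, 9 is equally long). No protecting-group steps are used.

The three steps most likely to fail:

Step 2, the proposed new ring expansion. The risks are retro-aldol or cyclisation of the ring-opened dibromoketone alkoxide, and condensation of the ketene during a non-acidic quench. The fallback uses known chemistry and sets out from 4. Catalytic NaOMe in MeOH at 0 °C opens the β-lactone at the acyl carbon and removes the silyl group, giving methyl (2R,3S)-3-hydroxy-2-methylpent-4-ynoate F2. TBSOTf and 2,6-lutidine give methyl (2R,3S)-3-[(tert-butyldimethylsilyl)oxy]-2-methylpent-4-ynoate F3. The established Kowalski ester homologation (CH2Br2/LiTMP, then n-BuLi with one extra equivalent for the alkyne C–H, HCl/MeOH quench) gives methyl (3S,4S)-4-[(tert-butyldimethylsilyl)oxy]-3-methylhex-5-ynoate F4. HF·pyridine removes the silyl ether and the γ-hydroxy ester closes, coming back to the route at 8.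

Step 7, the α-alkenylation. The risks are proton transfer to the more acidic product (epimerisation at C3 or drift of the diene into conjugation), β-hydride loss to the butenolide, and interference from the two alkoxides. The fallback reverses the polarity and sets out from 13. Silyl ketene acetal formation (LiHMDS/TMSCl) and NBS give (3S,4R,5S)-3-bromo-5-[(2E,4E,6R)-6-(hydroxymethyl)deca-2,4-dien-2-yl]-4-methyloxolan-2-one F5. Iodine–lithium exchange on 16 (as its alkoxide) and ZnCl2 give [(1E,3E)-5-(chlorozincoxy)-2-methylpenta-1,3-dien-1-yl]zinc chloride F6. A Ni-catalysed Negishi alkenylation of the α-bromo lactone (NiCl2·glyme, bipyridine-type ligand, DMA/THF) proceeds through the C3 radical, which is captured anti to the C4 methyl, and comes back to the route at 18.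

Step 1, the trans-selective cyclocondensation. The ynal is an untested aldehyde class for this catalyst type; the trans:cis ratio may be low, or bromide or amine may add to the triple bond. The fallback sets out from 2. Acetyl bromide and iPr2NEt with an Al(III)–triamine catalyst (acyl halide–aldehyde cyclocondensation, established for ynals) give (S)-4-[(trimethylsilyl)ethynyl]oxetan-2-one F1. NaHMDS and MeI at −78 °C methylate the β-lactone enolate anti to the C4 substituent, coming back to the route at 4.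

## Further compounds

F1 | step 1 | (S)-4-[(trimethylsilyl)ethynyl]oxetan-2-one | C[Si](C)(C)C#C[C@H]1OC(=O)C1
F2 | step 2 | methyl (2R,3S)-3-hydroxy-2-methylpent-4-ynoate | C#C[C@@H](O)[C@@H](C)C(=O)OC
F3 | step 2 | methyl (2R,3S)-3-[(tert-butyldimethylsilyl)oxy]-2-methylpent-4-ynoate | C#C[C@@H](O[Si](C)(C)C(C)(C)C)[C@@H](C)C(=O)OC
F4 | step 2 | methyl (3S,4S)-4-[(tert-butyldimethylsilyl)oxy]-3-methylhex-5-ynoate | C#C[C@@H](O[Si](C)(C)C(C)(C)C)[C@@H](C)CC(=O)OC
F5 | step 7 | (3S,4R,5S)-3-bromo-5-[(2E,4E,6R)-6-(hydroxymethyl)deca-2,4-dien-2-yl]-4-methyloxolan-2-one | CCCC[C@H](/C=C/C=C(\C)[C@H]1OC(=O)[C@@H](Br)[C@@H]1C)CO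
F6 | step 7 | [(1E,3E)-5-(chlorozincoxy)-2-methylpenta-1,3-dien-1-yl]zinc chloride | Cl[Zn]/C=C(C)/C=C/CO[Zn]Cl
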